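**Retrosynthetic overview**

1. The coumarin ether is disconnected at C11–O (Mitsunobu reaction with umbelliferone), leaving (5R,9R,10S)-11-hydroxydrim-7-en-3-one, carried as its silyl ether.
2. Rings A and B are made together in one cationic step: ring B (C5–C10) comes from the five-membered ring of a 2-methylbicyclo[3.1.0]hexan-2-ol by cyclopropylcarbinyl → homoallyl ring enlargement, and the opened cyclopropane carbon C5 is captured by a tethered silyl enol ether (C4), which closes ring A.
3. The enabling feature is that C5 of ring B is homoallylic to the C7=C8(CH3) double bond (C5–C6–C7=C8) and is also the ring-fusion atom bonded to C4, the gem-dimethyl carbon α to the C3 ketone of ring A. C5–C6–C7=C8 is therefore the retron of a tertiary cyclopropylcarbinyl cation, and C4 can arrive as an enol silane.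
4. The bicyclo[3.1.0]hexane comes from intramolecular cyclopropanation by a lithiated terminal epoxide; all fifteen skeletal carbons and the C9/C10 stereocentres come from an enantioselective Ireland–Claisen rearrangement of geranyl 3-methylbut-3-enoate.
5. Ring order: cyclopropane plus five-membered ring (step 6), then rings A and B together (step 11), then the aryl ether (step 13).

Key step: step 11

Atom numbers in the text are drimane numbers of the target (ring A: C1–C5 and C10; ring B: C5–C10; C11 = CH2O on C9; C12 = CH3 on C8; C15 = CH3 on C10). The target has 5α-H, 10β-CH3 and 9β-H, so C11 is trans to the angular methyl.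

Assumption: the (R,R)-configured boron controller is taken to deliver the (2R,3S) acid 5 in step 2; should the sense of induction be the opposite, its (S,S) enantiomer is used with no other change.

**Route**

Step 1
Reactants: 1 geraniol; 2 3-methylbut-3-enoic acid
Product: 3 geranyl 3-methylbut-3-enoate
Conditions: DCC, DMAP (5 mol %), CH2Cl2, 0 °C
Reagents that add atoms: none
Why: Steglich esterification of a primary allylic alcohol with an unhindered acid is routine, and the low temperature with only catalytic DMAP should keep the β,γ-double bond of the acid from moving into conjugation; no stereocentre is formed.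

Step 2
Reactants: 3 geranyl 3-methylbut-3-enoate
Product: 5 (2R,3S)-3-ethenyl-3,7-dimethyl-2-(prop-1-en-2-yl)oct-6-enoic acid, via boron ketene acetal 4 (not isolated)
Conditions: (R,R)-bis-sulfonamide + BBr3, CH2Cl2, rt (bromoborane formed, volatiles removed); then 3, i-Pr2NEt, CH2Cl2, −78 °C, then −20 → 4 °C; aqueous work-up
Reagents that add atoms: none
Why: Enantioselective Ireland–Claisen rearrangement through a chiral boron ketene acetal, in which soft enolization of the doubly activated α-CH2 gives 4 with the isopropenyl group cis to O–B, and the chair transition state with the (E)-trisubstituted geranyl alkene (C15 methyl axial, homoprenyl chain equatorial, isopropenyl equatorial) sets C9 and the quaternary C10 in the (2R,3S) relationship while the C2-symmetric sulfonamide ligand on boron selects the face.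

Step 3
Reactants: 5 (2R,3S)-3-ethenyl-3,7-dimethyl-2-(prop-1-en-2-yl)oct-6-enoic acid
Product: 6 (2R,3S)-3-ethenyl-3,7-dimethyl-2-(prop-1-en-2-yl)oct-6-en-1-ol
Conditions: LiAlH4, THF, 0 °C → reflux
Reagents that add atoms: none
Why: LiAlH4 reduction of a carboxylic acid to the primary alcohol leaves the three isolated alkenes and both stereocentres untouched.

Step 4
Reactants: 6 (2R,3S)-3-ethenyl-3,7-dimethyl-2-(prop-1-en-2-yl)oct-6-en-1-ol
Product: 7 (2R,3S)-3-ethenyl-3,7-dimethyl-2-(2-methyloxiran-2-yl)oct-6-en-1-ol (both epimers at the oxirane carbon)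
Conditions: VO(acac)2 (5 mol %), t-BuOOH (in decane), CH2Cl2, 0 °C → rt
Reagents that add atoms: tert-butyl hydroperoxide, CC(C)(C)OO
Why: Hydroxyl-directed epoxidation with VO(acac)2 and t-BuOOH should reach only the homoallylic 1,1-disubstituted alkene, because the monosubstituted vinyl group is one carbon further away and much less nucleophilic and the trisubstituted alkene is remote; the configuration of the new oxirane carbon does not matter since this carbon later becomes the cationic centre.

Step 5
Reactants: 7 (2R,3S)-3-ethenyl-3,7-dimethyl-2-(2-methyloxiran-2-yl)oct-6-en-1-ol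
Product: 8 tert-butyldiphenylsilyl ether of 7
Conditions: t-BuPh2SiCl, imidazole, DMF, rt
Reagents that add atoms: tert-butyl(chloro)diphenylsilane, CC(C)(C)[Si](Cl)(c1ccccc1)c1ccccc1
Why: Standard silylation of the primary alcohol, with the bulky and weakly Lewis-basic silyl ether chosen so that the C11 oxygen neither disturbs the carbenoid of step 6 nor captures the cation of step 11.

Step 6
Reactants: 8 tert-butyldiphenylsilyl ether of 7
Product: 10 bicyclic carbinol (2-methylbicyclo[3.1.0]hexan-2-ol core; cyclopropane syn to the C15 methyl), via oxiranyllithium 9 (not isolated)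
Conditions: LiN(C9H18) (lithium 2,2,6,6-tetramethylpiperidide, 2.5 equiv), t-BuOMe, 0 °C → rt; then H2O
Reagents that add atoms: none
Why: Intramolecular cyclopropanation of an unsaturated terminal epoxide through its α-lithiated form, in which oxiranyllithium 9 acts as a carbenoid whose carbon (C7) adds across the vinyl group with loss of its C–O bond to leave the tertiary alkoxide at C8; the cyclopropane should form on the face of the new five-membered ring that carries H9 and the C15 methyl so that the two large groups (CH2OSi and the homoprenyl chain, already cis to each other from step 2) end up exo, which sets C5 and C7.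

Step 7
Reactants: 10 bicyclic carbinol
Product: 11 side-chain epoxide of 10 (both epimers at the new oxirane CH)
Conditions: dimethyldioxirane (acetone solution), 0 °C
Reagents that add atoms: dimethyldioxirane, CC1(C)OO1
Why: Epoxidation of the only remaining alkene by neutral dimethyldioxirane avoids any acid that would ionize the tertiary cyclopropyl carbinol, and the new oxirane stereocentre is removed again in step 9.

Step 8
Reactants: 11 side-chain epoxide of 10
Product: 12 allylic alcohol (side chain CH2CH2CH(OH)C(CH3)=CH2; both carbinol epimers)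
Conditions: Et2Al(NC9H18) (from Et2AlCl and LiN(C9H18)), toluene, 0 °C; aqueous tartrate work-up
Reagents that add atoms: none
Why: Base-induced isomerization of a trisubstituted epoxide to an allylic alcohol with an aluminium amide, in which a methyl proton is removed syn to the oxygen so that the secondary alcohol next to a 1,1-disubstituted alkene results; the carbinol stereocentre is removed again in step 9.

Step 9
Reactants: 12 allylic alcohol
Product: 13 isopropenyl ketone (side chain CH2CH2C(=O)C(CH3)=CH2)
Conditions: Dess–Martin periodinane, NaHCO3, CH2Cl2, 0 °C → rt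
Reagents that add atoms: none
Why: Dess–Martin oxidation of the secondary allylic alcohol under buffered conditions gives the enone and leaves the tertiary alcohol, the cyclopropane and the silyl ether untouched.

Step 10
Reactants: 13 isopropenyl ketone
Product: 15 bis(triethylsilyl) compound (tertiary Et3Si ether plus tetrasubstituted Et3Si enol ether), via potassium enolate 14 (not isolated)
Conditions: K[(s-Bu)3BH], THF, −78 °C; then Et3N, Et3SiOTf, −78 → 0 °C
Reagents that add atoms: triethylsilyl trifluoromethanesulfonate, CC[Si](CC)(CC)OS(=O)(=O)C(F)(F)F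
Why: Conjugate reduction of a β-unsubstituted enone by the hindered borohydride gives the regiodefined tetrasubstituted potassium enolate 14, which Et3SiOTf silylates on oxygen while the tertiary alcohol is silylated as well, so the enol ether points only toward C4 and the regiochemistry problem of enolizing an isopropyl ketone never arises.

Step 11
Reactants: 15 bis(triethylsilyl) compound
Product: 17 (5R,9R,10S)-11-(tert-butyldiphenylsilyloxy)drim-7-en-3-one, via cyclopropylcarbinyl cation 16 (not isolated)
Conditions: Et3SiOTf (20 mol %), 2,6-di-tert-butyl-4-methylpyridine (30 mol %), CH2Cl2, −78 → −40 °C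
Reagents that add atoms: none
Why: Proposed new method: Et3SiOTf removes the tertiary silyloxy group as (Et3Si)2O to give the tertiary cyclopropylcarbinyl cation 16 (C8), which is delocalized into the cyclopropane; the tethered enol ether carbon C4 then attacks the cyclopropane carbon C5 from the side opposite the C5–C7 bond, that bond breaks to become the C7=C8 double bond, and the Et3Si group passes from the enol oxygen to triflate, so the catalyst returns. The closest known reactions are the acid-catalysed sabinene hydrate → terpinen-4-ol and cyclopropylcarbinyl → homoallyl rearrangements (the same ring enlargement with water or halide as nucleophile) and the Lewis-acid α-tert-alkylation of silyl enol ethers. Ring B arises by one-carbon expansion of the five-membered ring C5–C7–C8–C9–C10 through scission of the internal cyclopropane bond, which inserts C6 between C5 and C7, and ring A is closed by a 6-exo-tet attack of C4 on C5. C5 is the only new stereocentre and is set by inversion: because the cyclopropane is syn to the C15 methyl, C4 ends up anti to the C10–C1 bond and the ring fusion is trans (5α-H), while C9 and C10 are carried through unchanged and C4 is not stereogenic. The step needs attack at C5 and not at C6 or C8, and capture faster than proton loss: only attack at C5 closes a six-membered ring (C6 or C8 would give seven-membered rings), the tetrasubstituted enol silane is a strong π-nucleophile held next to C5, and the hindered pyridine removes traces of TfOH.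

Step 12
Reactants: 17 (5R,9R,10S)-11-(tert-butyldiphenylsilyloxy)drim-7-en-3-one
Product: 18 (5R,9R,10S)-11-hydroxydrim-7-en-3-one
Conditions: Bu4NF, THF, rt; then H2O
Reagents that add atoms: none
Why: Fluoride cleaves the primary silyl ether, and the ketone, the trisubstituted alkene and the three stereocentres are inert to Bu4NF at room temperature.

Step 13
Reactants: 18 (5R,9R,10S)-11-hydroxydrim-7-en-3-one; 19 umbelliferone
Product: 20 target, 7-{[(1R,4aR,8aS)-2,5,5,8a-tetramethyl-6-oxo-1,4,4a,5,6,7,8,8a-octahydronaphthalen-1-yl]methoxy}-2H-chromen-2-one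
Conditions: PPh3, diisopropyl azodicarboxylate, THF, 0 → 40 °C
Reagents that add atoms: none
Why: Mitsunobu etherification of a primary alcohol with an acidic phenol forms the C11–O–aryl bond at the CH2 carbon, so no stereocentre is touched, and the neutral conditions spare the lactone and the ketone.

**Compound list**

1 | geraniol, (2E)-3,7-dimethylocta-2,6-dien-1-ol | CC(C)=CCC/C(C)=C/CO | starting material
2 | 3-methylbut-3-enoic acid | CC(=C)CC(=O)O | starting material
3 | geranyl 3-methylbut-3-enoate | CC(C)=CCC/C(C)=C/COC(=O)CC(C)=C | intermediate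
4 | boron ketene acetal of 3 (isopropenyl cis to O–B; (4R,5R)-diazaborolidine on oxygen) | CC(C)=CCC/C(C)=C/CO/C(OB1N(S(=O)(=O)c2cc(cc(c2)C(F)(F)F)C(F)(F)F)[C@H](c2ccccc2)[C@@H](c2ccccc2)N1S(=O)(=O)c1cc(cc(c1)C(F)(F)F)C(F)(F)F)=C/C(C)=C | intermediate
5 | (2R,3S)-3-ethenyl-3,7-dimethyl-2-(prop-1-en-2-yl)oct-6-enoic acid | OC(=O)[C@H](C(C)=C)[C@](C)(C=C)CCC=C(C)C | intermediate
6 | (2R,3S)-3-ethenyl-3,7-dimethyl-2-(prop-1-en-2-yl)oct-6-en-1-ol | OC[C@H](C(C)=C)[C@](C)(C=C)CCC=C(C)C | intermediate
7 | (2R,3S)-3-ethenyl-3,7-dimethyl-2-(2-methyloxiran-2-yl)oct-6-en-1-ol, both epimers at the oxirane carbon | OC[C@H](C1(C)CO1)[C@](C)(C=C)CCC=C(C)C | intermediate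
8 | tert-butyldiphenylsilyl ether of 7 | CC(C)(C)[Si](c1ccccc1)(c1ccccc1)OC[C@H](C1(C)CO1)[C@](C)(C=C)CCC=C(C)C | intermediate
9 | oxiranyllithium from 8 (lithium on the oxirane CH2 carbon) | CC(C)(C)[Si](c1ccccc1)(c1ccccc1)OC[C@H](C1(C)OC1[Li])[C@](C)(C=C)CCC=C(C)C | intermediate
10 | 3-[(tert-butyldiphenylsilyloxy)methyl]-2,4-dimethyl-4-(4-methylpent-3-en-1-yl)bicyclo[3.1.0]hexan-2-ol; cyclopropane on the face carrying the 4-methyl and H-3, silyloxymethyl and side chain on the other face, both epimers at C-2 | CC(C)=CCC[C@]1(C)[C@H](CO[Si](c2ccccc2)(c2ccccc2)C(C)(C)C)C(C)(O)[C@H]2C[C@@H]12 | intermediate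
11 | side-chain epoxide of 10, 4-[2-(3,3-dimethyloxiran-2-yl)ethyl] analogue, both epimers at the oxirane CH | CC1(C)OC1CC[C@]2(C)[C@H](CO[Si](c3ccccc3)(c3ccccc3)C(C)(C)C)C(C)(O)[C@H]3C[C@@H]23 | intermediate
12 | allylic alcohol, 4-(3-hydroxy-4-methylpent-4-en-1-yl) analogue, both carbinol epimers | C=C(C)C(O)CC[C@]1(C)[C@H](CO[Si](c2ccccc2)(c2ccccc2)C(C)(C)C)C(C)(O)[C@H]2C[C@@H]12 | intermediate
13 | isopropenyl ketone, 4-(4-methyl-3-oxopent-4-en-1-yl) analogue | C=C(C)C(=O)CC[C@]1(C)[C@H](CO[Si](c2ccccc2)(c2ccccc2)C(C)(C)C)C(C)(O)[C@H]2C[C@@H]12 | intermediate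
14 | potassium enolate from 13 (tetrasubstituted, toward C4) | CC(C)=C([O-])CC[C@]1(C)[C@H](CO[Si](c2ccccc2)(c2ccccc2)C(C)(C)C)C(C)(O)[C@H]2C[C@@H]12.[K+] | intermediate
15 | bis(triethylsilyl) compound: tertiary Et3Si ether and Et3Si enol ether of 13 | CC(C)=C(O[Si](CC)(CC)CC)CC[C@]1(C)[C@H](CO[Si](c2ccccc2)(c2ccccc2)C(C)(C)C)C(C)(O[Si](CC)(CC)CC)[C@H]2C[C@@H]12 | intermediate
16 | tertiary cyclopropylcarbinyl cation (C8) as its triflate | CC(C)=C(O[Si](CC)(CC)CC)CC[C@]1(C)[C@H](CO[Si](c2ccccc2)(c2ccccc2)C(C)(C)C)[C+](C)[C@H]2C[C@@H]12.[O-]S(=O)(=O)C(F)(F)F | intermediate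
17 | (5R,9R,10S)-11-(tert-butyldiphenylsilyloxy)drim-7-en-3-one (5α-H, 9β-H, 10β-CH3) | CC1=CC[C@H]2C(C)(C)C(=O)CC[C@]2(C)[C@@H]1CO[Si](c1ccccc1)(c1ccccc1)C(C)(C)C | intermediate
18 | (5R,9R,10S)-11-hydroxydrim-7-en-3-one | CC1=CC[C@H]2C(C)(C)C(=O)CC[C@]2(C)[C@@H]1CO | intermediate
19 | umbelliferone, 7-hydroxy-2H-chromen-2-one | Oc1ccc2ccc(=O)oc2c1 | starting material
20 | 7-{[(1R,4aR,8aS)-2,5,5,8a-tetramethyl-6-oxo-1,4,4a,5,6,7,8,8a-octahydronaphthalen-1-yl]methoxy}-2H-chromen-2-one | CC1=CC[C@H]2C(C)(C)C(=O)CC[C@]2(C)[C@@H]1COc1ccc2ccc(=O)oc2c1 | target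

**Step count and risks**

Total step count: 13. Longest linear sequence: 13 steps (from geraniol and 3-methylbut-3-enoic acid to 20).

Steps most likely to fail:

Step 11 (Proposed new method). What may go wrong: proton loss from the tertiary cyclopropylcarbinyl cation, or protodesilylation of the enol ether, may outrun C–C bond formation at the secondary cyclopropane carbon. The fallback keeps the same ring enlargement but uses water as the nucleophile and closes ring A afterwards with known reactions; it sets out from 13 and returns at 17. Enone 13 in dilute aqueous acid (HClO4, THF–H2O, 0 °C) should undergo the known hydrolytic cyclopropylcarbinyl → homoallyl ring enlargement to the ring-expanded cyclohexenol F1. Dess–Martin oxidation should give the diketone F2. Copper hydride reductive aldol cyclization ([(Ph3P)CuH]6, toluene, rt) should add the C4 enolate to the C5 ketone and close ring A to the hydroxy diketone F3. Ionic hydrogenation (Et3SiH, BF3·OEt2, CH2Cl2, −78 °C) should then replace the tertiary 5-OH by hydrogen delivered from the α face, anti to the angular methyl, which gives 17.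

Step 6. What may go wrong: β-deprotonation with ring opening to an allylic alkoxide may outrun α-lithiation of the hindered 2,2-disubstituted oxirane, or the carbenoid may add with poor facial selectivity. The fallback replaces the lithium carbenoid by a rhodium carbenoid; it sets out from 8 and returns at 10. Periodic acid (H5IO6, THF–H2O) should cleave the oxirane of 8 to the methyl ketone F4. Detrifluoroacetylative diazo transfer (LiN(SiMe3)2, CF3CO2CH2CF3, −78 °C; then MsN3, Et3N, H2O) should give, through the trifluoroacetyl diketone F5, the diazoketone F6. Rh2(OAc)4 (CH2Cl2, rt) should effect intramolecular cyclopropanation of the vinyl group to the bicyclic ketone F7, in which the centre α to the carbonyl (C9) can settle in the exo configuration. MeMgBr with CeCl3 (THF, −78 °C) should add from the exo face and give 10 as a single carbinol epimer.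

Step 2. What may go wrong: loss of ketene acetal geometry or weak facial discrimination would lower the diastereo- or enantioselectivity, and the ester may isomerize to the conjugated senecioate before enolization. The fallback drops reagent control in favour of a racemic rearrangement and resolution; it sets out from 3 and returns at 5. LiN(i-Pr)2 and Me3SiCl in THF–DMPU (−78 °C → rt) should give the silyl ketene acetal F8 with the isopropenyl group cis to OSi and, after the [3,3] shift and hydrolysis, the racemate of 5. Crystallization of the (R)-1-phenylethylammonium salt F9 (or of the salt of the mirror-image amine, whichever is less soluble for the wanted enantiomer), followed by acidification, should give 5.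

**Further compounds**

F1 | step 11 | ring-expanded cyclohexenol: 5-hydroxy-cyclohex-3-ene (ring B) carrying the enone side chain on C10 | CC1=CC[C@@H](O)[C@](C)(CCC(=O)C(C)=C)[C@@H]1CO[Si](c1ccccc1)(c1ccccc1)C(C)(C)C
F2 | step 11 | diketone from oxidation of F1 (C5 ketone) | CC1=CCC(=O)[C@](C)(CCC(=O)C(C)=C)[C@@H]1CO[Si](c1ccccc1)(c1ccccc1)C(C)(C)C
F3 | step 11 | 5-hydroxy-11-(tert-butyldiphenylsilyloxy)drim-7-en-3-one, both epimers at C5 | CC1=CCC2(O)C(C)(C)C(=O)CC[C@]2(C)[C@@H]1CO[Si](c1ccccc1)(c1ccccc1)C(C)(C)C
F4 | step 6 | methyl ketone from oxirane cleavage of 8 | CC(C)(C)[Si](c1ccccc1)(c1ccccc1)OC[C@H](C(C)=O)[C@](C)(C=C)CCC=C(C)C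
F5 | step 6 | trifluoroacetyl diketone from F4 | CC(C)(C)[Si](c1ccccc1)(c1ccccc1)OC[C@H](C(=O)CC(=O)C(F)(F)F)[C@](C)(C=C)CCC=C(C)C
F6 | step 6 | diazoketone | CC(C)(C)[Si](c1ccccc1)(c1ccccc1)OC[C@H](C(=O)C=[N+]=[N-])[C@](C)(C=C)CCC=C(C)C
F7 | step 6 | bicyclo[3.1.0]hexan-2-one corresponding to 10 | CC(C)=CCC[C@]1(C)[C@H](CO[Si](c2ccccc2)(c2ccccc2)C(C)(C)C)C(=O)[C@H]2C[C@@H]12
F8 | step 2 | trimethylsilyl ketene acetal of 3 (isopropenyl cis to OSi) | CC(C)=CCC/C(C)=C/CO/C(O[Si](C)(C)C)=C/C(C)=C
F9 | step 2 | (R)-1-phenylethylammonium salt of 5 | [O-]C(=O)[C@H](C(C)=C)[C@](C)(C=C)CCC=C(C)C.C[C@@H]([NH3+])c1ccccc1
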